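**Retrosynthetic overview**
1. Target ⇒ late C8–O acylation with the bought (R)-chlorohydrin acid 27, C13–O acetylation, and unmasking of a C1 methyl ketal to the C1/C4 hemiketal.
2. Ten-membered ring ⇒ C5–C6 bond by intramolecular vinylogous aldol condensation of the butenolide γ-carbon onto a C5 aldehyde, which also creates the 5E enol-lactone alkene.
3. Butenolide ring ⇒ 2-ethoxyfuran made by Diels–Alder/retro-Diels–Alder of ynoate 13 with 5-ethoxy-4-methyloxazole 14 (key step, loss of MeCN).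
4. Oxolane (C1–C4 + O) ⇒ Michael addition of the L-lactate-derived dioxolanone enolate (sets C4) to vinyl ketone 8, then ketalisation; C8 and C10 ⇒ trans-methylation of the L-glutamate-derived lactone 1.
5. Ring order: oxolane ketal → furan (latent butenolide) → ten-membered carbocycle → hemiketal.

Assumption: 1, 9, 14 and 27 are bought as catalogue compounds (1 from L-glutamic acid, 9 from L-lactic acid, 27 as the single R enantiomer); atom labels C1–C15 follow germacranolide numbering of the target (C1 hemiketal carbon, C4 carbinol carbon, C5=C6, C7=C11, C8 acyloxy carbon, C10 methyl-bearing carbon, C12 lactone C=O, C13 CH2OAc).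

**Step 1**
Reactants: 1 (S)-5-[(trityloxy)methyl]dihydrofuran-2(3H)-one
Product: 2 (3R,5S)-3-methyl-5-[(trityloxy)methyl]dihydrofuran-2(3H)-one
Conditions: LiN(i-Pr)2, THF, −78 °C; MeI, −78 °C
Reagents that add atoms: iodomethane, CI
Why: Lactone enolate alkylation in which the bulky CH2OTr group at C8 shields one face, so methyl enters trans and sets C10 (R).

**Step 2**
Reactants: 2 (3R,5S)-3-methyl-5-[(trityloxy)methyl]dihydrofuran-2(3H)-one
Product: 4 (2R,4S)-N-methoxy-N,2-dimethyl-4-[(triisopropylsilyl)oxy]-5-(trityloxy)pentanamide, via chloromagnesium alkoxide 3 (not isolated)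
Conditions: MeNH(OMe)·HCl, i-PrMgCl, THF, −20 °C; then i-Pr3SiOTf, 2,6-lutidine, −20 → 0 °C
Reagents that add atoms: N,O-dimethylhydroxylamine hydrochloride, CNOC.Cl; triisopropylsilyl trifluoromethanesulfonate, CC(C)[Si](C(C)C)(C(C)C)OS(=O)(=O)C(F)(F)F
Why: Weinreb aminolysis of the lactone by the magnesium amide, with in-flask silylation of the released C8 alkoxide so that it cannot relactonise; no stereocentre is touched.

**Step 3**
Reactants: 4 (2R,4S)-N-methoxy-N,2-dimethyl-4-[(triisopropylsilyl)oxy]-5-(trityloxy)pentanamide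
Product: 5 (2R,4S)-5-hydroxy-N-methoxy-N,2-dimethyl-4-[(triisopropylsilyl)oxy]pentanamide
Conditions: p-TsOH·H2O (cat.), MeOH/CH2Cl2, 0 °C
Reagents that add atoms: none
Why: Acid-catalysed SN1 methanolysis of the trityl ether, which the secondary triisopropylsilyl ether survives.

**Step 4**
Reactants: 5 (2R,4S)-5-hydroxy-N-methoxy-N,2-dimethyl-4-[(triisopropylsilyl)oxy]pentanamide
Product: 6 (2R,4S)-N-methoxy-N,2-dimethyl-5-oxo-4-[(triisopropylsilyl)oxy]pentanamide
Conditions: Dess–Martin periodinane, pyridine, CH2Cl2, 0 °C → rt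
Reagents that add atoms: none
Why: Dess–Martin oxidation under buffered conditions gives the α-silyloxy aldehyde without epimerising C8.

**Step 5**
Reactants: 6 (2R,4S)-N-methoxy-N,2-dimethyl-5-oxo-4-[(triisopropylsilyl)oxy]pentanamide
Product: 7 (2R,4S)-N-methoxy-N,2-dimethyl-4-[(triisopropylsilyl)oxy]hex-5-ynamide
Conditions: dimethyl (1-diazo-2-oxopropyl)phosphonate, K2CO3, MeOH, 0 °C → rt
Reagents that add atoms: dimethyl (1-diazo-2-oxopropyl)phosphonate (Ohira–Bestmann reagent), CC(=O)C(=[N+]=[N-])P(=O)(OC)OC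
Why: Seyferth–Gilbert homologation (Ohira–Bestmann variant) turns the aldehyde into the terminal alkyne C7≡C11 under mild carbonate conditions that leave C8 and C10 intact.

**Step 6**
Reactants: 7 (2R,4S)-N-methoxy-N,2-dimethyl-4-[(triisopropylsilyl)oxy]hex-5-ynamide
Product: 8 (4R,6S)-4-methyl-6-[(triisopropylsilyl)oxy]oct-1-en-7-yn-3-one
Conditions: CH2=CHMgBr (2.5 equiv), THF, −78 → 0 °C; inverse quench into cold 1 M HCl
Reagents that add atoms: vinylmagnesium bromide, C=C[Mg]Br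
Why: Weinreb ketone synthesis in which the chelated tetrahedral adduct stops over-addition (one equivalent of Grignard is spent on the alkyne C–H) and the acidic quench keeps the liberated amine off the enone.

**Step 7**
Reactants: 8 (4R,6S)-4-methyl-6-[(triisopropylsilyl)oxy]oct-1-en-7-yn-3-one; 9 (2S,5S)-2-tert-butyl-5-methyl-1,3-dioxolan-4-one
Product: 11 (2S,5R)-2-tert-butyl-5-methyl-5-[(4R,6S)-4-methyl-3-oxo-6-[(triisopropylsilyl)oxy]oct-7-yn-1-yl]-1,3-dioxolan-4-one, via lithium enolate 10 (not isolated)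
Conditions: 9, LiN(i-Pr)2, THF, −78 °C; then 8, DMPU, −78 °C; NH4Cl (aq.)
Reagents that add atoms: none
Why: Michael addition of the Seebach lactate enolate (self-regeneration of stereocentres) forms C3–C4, and attack anti to the tert-butyl group sets C4 (R).

**Step 8**
Reactants: 11 (2S,5R)-2-tert-butyl-5-methyl-5-[(4R,6S)-4-methyl-3-oxo-6-[(triisopropylsilyl)oxy]oct-7-yn-1-yl]-1,3-dioxolan-4-one
Product: 12 methyl (2R)-5-methoxy-2-methyl-5-[(2R,4S)-4-[(triisopropylsilyl)oxy]hex-5-yn-2-yl]oxolane-2-carboxylate (both C1 ketal epimers)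
Conditions: p-TsOH·H2O (cat.), MeOH, HC(OMe)3, rt
Reagents that add atoms: methanol, CO
Why: Acid methanolysis of the acylal-type dioxolanone frees the C4 tertiary alcohol, which closes onto the C1 ketone to give the cyclic methyl ketal; this protects C1 and stops C10 from epimerising later.

**Step 9**
Reactants: 12 methyl (2R)-5-methoxy-2-methyl-5-[(2R,4S)-4-[(triisopropylsilyl)oxy]hex-5-yn-2-yl]oxolane-2-carboxylate
Product: 13 methyl (2R)-5-methoxy-5-[(2R,4S)-7-methoxy-7-oxo-4-[(triisopropylsilyl)oxy]hept-5-yn-2-yl]-2-methyloxolane-2-carboxylate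
Conditions: LiN(i-Pr)2, THF, −78 °C; ClCO2Me
Reagents that add atoms: methyl chloroformate, COC(=O)Cl
Why: Acylation of the lithium acetylide gives the ynoate (its ester carbon becomes C13); the other ester is α-quaternary and cannot enolise.

**Step 10 (key step)**
Reactants: 13 methyl (2R)-5-methoxy-5-[(2R,4S)-7-methoxy-7-oxo-4-[(triisopropylsilyl)oxy]hept-5-yn-2-yl]-2-methyloxolane-2-carboxylate; 14 5-ethoxy-4-methyl-1,3-oxazole
Product: 16 methyl 2-ethoxy-4-{(1S,3R)-3-[(5R)-2-methoxy-5-(methoxycarbonyl)-5-methyloxolan-2-yl]-1-[(triisopropylsilyl)oxy]butyl}furan-3-carboxylate, via bridged cycloadduct 15 (not isolated)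
Conditions: 14 (5 equiv), toluene, 110 °C, sealed tube
Reagents that add atoms: none
Why: Diels–Alder addition of the ynoate across C2/C5 of the oxazole and retro-Diels–Alder loss of acetonitrile (Kondrat'eva furan synthesis) build the furanone ring; the alkoxy-bearing oxazole carbon bonds to the ester-bearing alkyne carbon, so C12(OEt) sits next to C11 and the C8 arm ends on C7.

**Step 11**
Reactants: 16 methyl 2-ethoxy-4-{(1S,3R)-3-[(5R)-2-methoxy-5-(methoxycarbonyl)-5-methyloxolan-2-yl]-1-[(triisopropylsilyl)oxy]butyl}furan-3-carboxylate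
Product: 18 3-(hydroxymethyl)-4-{(1S,3R)-3-[(2S,5R)-5-(hydroxymethyl)-2-methoxy-5-methyloxolan-2-yl]-1-[(triisopropylsilyl)oxy]butyl}furan-2(5H)-one, via furan diol 17 (not isolated)
Conditions: (i-Bu)2AlH, CH2Cl2, −78 → 0 °C; aq. KNaC4H4O6; crude in MeOH, PPTS, 0 °C; aq. NaHCO3; SiO2 separation of the ketal epimers (unwanted C1 epimer re-equilibrated with PPTS/MeOH)
Reagents that add atoms: water, O
Why: Hydride reduction of both esters, then C-protonation of the 2-ethoxyfuran (a cyclic ketene acetal) and hydrolysis of the resulting orthoester unveil the butenolide, while the methyl ketal only exchanges with the solvent.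

**Step 12**
Reactants: 18 3-(hydroxymethyl)-4-{(1S,3R)-3-[(2S,5R)-5-(hydroxymethyl)-2-methoxy-5-methyloxolan-2-yl]-1-[(triisopropylsilyl)oxy]butyl}furan-2(5H)-one
Product: 19 3-{[(tert-butyldimethylsilyl)oxy]methyl}-4-{(1S,3R)-3-[(2S,5R)-5-(hydroxymethyl)-2-methoxy-5-methyloxolan-2-yl]-1-[(triisopropylsilyl)oxy]butyl}furan-2(5H)-one
Conditions: t-BuMe2SiCl (1.05 equiv), imidazole, CH2Cl2, −20 °C
Reagents that add atoms: tert-butyldimethylsilyl chloride, CC(C)(C)[Si](C)(C)Cl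
Why: Selective silylation of the unhindered allylic C13 alcohol over the neopentyl C5 alcohol; a silyl ether is chosen because an acetate at C13 would be expelled from the later dienolate.

**Step 13**
Reactants: 19 3-{[(tert-butyldimethylsilyl)oxy]methyl}-4-{(1S,3R)-3-[(2S,5R)-5-(hydroxymethyl)-2-methoxy-5-methyloxolan-2-yl]-1-[(triisopropylsilyl)oxy]butyl}furan-2(5H)-one
Product: 20 (2R,5S)-5-{(2R,4S)-4-[4-{[(tert-butyldimethylsilyl)oxy]methyl}-5-oxo-2,5-dihydrofuran-3-yl]-4-[(triisopropylsilyl)oxy]butan-2-yl}-5-methoxy-2-methyloxolane-2-carbaldehyde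
Conditions: Dess–Martin periodinane, pyridine, CH2Cl2, 0 °C → rt
Reagents that add atoms: none
Why: Dess–Martin oxidation gives the non-enolisable α-alkoxy C5 aldehyde.

**Step 14**
Reactants: 20 (2R,5S)-5-{(2R,4S)-4-[4-{[(tert-butyldimethylsilyl)oxy]methyl}-5-oxo-2,5-dihydrofuran-3-yl]-4-[(triisopropylsilyl)oxy]butan-2-yl}-5-methoxy-2-methyloxolane-2-carbaldehyde
Product: 23 (1S,4R,5E,8S,10R)-13-[(tert-butyldimethylsilyl)oxy]-1,4-epoxy-1-methoxy-8-[(triisopropylsilyl)oxy]germacra-5,7(11)-dien-12,6-olide, via lithium aldolate 21 (not isolated), via mesylate 22 (not isolated)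
Conditions: LiN(SiMe3)2, THF (1 mM, slow addition of 20), −78 °C; MeSO2Cl; DBU, −78 → 0 °C
Reagents that add atoms: none
Why: Intramolecular vinylogous aldol addition of the aromatic furanolate γ-carbon (C6) to the C5 aldehyde, then E1cB loss of mesylate; the C10 and C5 arms are cis on the oxolane in this ketal epimer, and the ten-membered ring forces the 5E geometry.

**Step 15**
Reactants: 23 (1S,4R,5E,8S,10R)-13-[(tert-butyldimethylsilyl)oxy]-1,4-epoxy-1-methoxy-8-[(triisopropylsilyl)oxy]germacra-5,7(11)-dien-12,6-olide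
Product: 25 (1S,4R,5E,8S,10R)-1,4-epoxy-1,8,13-trihydroxygermacra-5,7(11)-dien-12,6-olide, via diol ketal 24 (not isolated)
Conditions: Bu4NF, AcOH, THF, rt; then 1 M HCl, THF/H2O, 0 °C
Reagents that add atoms: water, O
Why: Buffered fluoride cleaves both silyl ethers and dilute acid hydrolyses the bridging methyl ketal to the hemiketal, whose C1 configuration (S) is fixed by the oxygen bridge to C4.

**Step 16**
Reactants: 25 (1S,4R,5E,8S,10R)-1,4-epoxy-1,8,13-trihydroxygermacra-5,7(11)-dien-12,6-olide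
Product: 26 (1S,4R,5E,8S,10R)-13-acetoxy-1,4-epoxy-1,8-dihydroxygermacra-5,7(11)-dien-12,6-olide
Conditions: AcCl (1.1 equiv), 2,4,6-collidine, CH2Cl2, −78 °C
Reagents that add atoms: acetyl chloride, CC(=O)Cl
Why: Selective acylation, because the primary allylic C13 hydroxyl reacts far faster than the hindered secondary C8 hydroxyl and the tertiary hemiketal hydroxyl.

**Step 17**
Reactants: 26 (1S,4R,5E,8S,10R)-13-acetoxy-1,4-epoxy-1,8-dihydroxygermacra-5,7(11)-dien-12,6-olide; 27 (R)-3-chloro-2-hydroxy-2-methylpropanoic acid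
Product: 29 (1S,4R,5E,8S,10R)-13-acetoxy-8-{[(2R)-3-chloro-2-hydroxy-2-methylpropanoyl]oxy}-1,4-epoxy-1-hydroxygermacra-5,7(11)-dien-12,6-olide (CNP0414417.3), via mixed anhydride 28 (not isolated)
Conditions: 27, 2,4,6-Cl3C6H2COCl, Et3N, THF, 0 °C; then 26, DMAP, toluene, rt
Reagents that add atoms: none
Why: Yamaguchi esterification of the C8 alcohol; the tertiary α-hydroxyl of 27 is too hindered to self-acylate and its bought stereocentre (R) is not touched.

**Compound list**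
1 | (S)-5-[(trityloxy)methyl]dihydrofuran-2(3H)-one | O=C1CC[C@@H](COC(c2ccccc2)(c2ccccc2)c2ccccc2)O1 | starting material
2 | (3R,5S)-3-methyl-5-[(trityloxy)methyl]dihydrofuran-2(3H)-one | O=C1[C@H](C)C[C@@H](COC(c2ccccc2)(c2ccccc2)c2ccccc2)O1 | intermediate
3 | chloromagnesium alkoxide of (2R,4S)-4-hydroxy-N-methoxy-N,2-dimethyl-5-(trityloxy)pentanamide | CON(C)C(=O)[C@H](C)C[C@H]([O-])COC(c1ccccc1)(c1ccccc1)c1ccccc1.[Mg+2].[Cl-] | intermediate
4 | (2R,4S)-N-methoxy-N,2-dimethyl-4-[(triisopropylsilyl)oxy]-5-(trityloxy)pentanamide | CON(C)C(=O)[C@H](C)C[C@H](O[Si](C(C)C)(C(C)C)C(C)C)COC(c1ccccc1)(c1ccccc1)c1ccccc1 | intermediate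
5 | (2R,4S)-5-hydroxy-N-methoxy-N,2-dimethyl-4-[(triisopropylsilyl)oxy]pentanamide | CON(C)C(=O)[C@H](C)C[C@H](O[Si](C(C)C)(C(C)C)C(C)C)CO | intermediate
6 | (2R,4S)-N-methoxy-N,2-dimethyl-5-oxo-4-[(triisopropylsilyl)oxy]pentanamide | CON(C)C(=O)[C@H](C)C[C@H](O[Si](C(C)C)(C(C)C)C(C)C)C=O | intermediate
7 | (2R,4S)-N-methoxy-N,2-dimethyl-4-[(triisopropylsilyl)oxy]hex-5-ynamide | CON(C)C(=O)[C@H](C)C[C@H](O[Si](C(C)C)(C(C)C)C(C)C)C#C | intermediate
8 | (4R,6S)-4-methyl-6-[(triisopropylsilyl)oxy]oct-1-en-7-yn-3-one | C=CC(=O)[C@H](C)C[C@H](O[Si](C(C)C)(C(C)C)C(C)C)C#C | intermediate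
9 | (2S,5S)-2-tert-butyl-5-methyl-1,3-dioxolan-4-one (cis; from L-lactic acid) | C[C@@H]1O[C@H](C(C)(C)C)OC1=O | starting material
10 | lithium (2S)-2-tert-butyl-5-methyl-1,3-dioxol-4-olate (enolate of 9) | CC1=C([O-])O[C@@H](C(C)(C)C)O1.[Li+] | intermediate
11 | (2S,5R)-2-tert-butyl-5-methyl-5-[(4R,6S)-4-methyl-3-oxo-6-[(triisopropylsilyl)oxy]oct-7-yn-1-yl]-1,3-dioxolan-4-one | C#C[C@@H](O[Si](C(C)C)(C(C)C)C(C)C)C[C@@H](C)C(=O)CC[C@@]1(C)O[C@H](C(C)(C)C)OC1=O | intermediate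
12 | methyl (2R)-5-methoxy-2-methyl-5-[(2R,4S)-4-[(triisopropylsilyl)oxy]hex-5-yn-2-yl]oxolane-2-carboxylate (C1 ketal epimers) | C#C[C@@H](O[Si](C(C)C)(C(C)C)C(C)C)C[C@@H](C)C1(OC)CC[C@](C)(C(=O)OC)O1 | intermediate
13 | methyl (2R)-5-methoxy-5-[(2R,4S)-7-methoxy-7-oxo-4-[(triisopropylsilyl)oxy]hept-5-yn-2-yl]-2-methyloxolane-2-carboxylate (C1 ketal epimers) | COC(=O)C#C[C@@H](O[Si](C(C)C)(C(C)C)C(C)C)C[C@@H](C)C1(OC)CC[C@](C)(C(=O)OC)O1 | intermediate
14 | 5-ethoxy-4-methyl-1,3-oxazole | CCOc1ocnc1C | starting material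
15 | bridged cycloadduct: 7-oxa-2-azabicyclo[2.2.1]hepta-2,5-diene with 1-OEt, 3-Me, 6-CO2Me and the C8 side chain on C5 | CCOC12OC(N=C1C)C([C@@H](O[Si](C(C)C)(C(C)C)C(C)C)C[C@@H](C)C3(OC)CC[C@](C)(C(=O)OC)O3)=C2C(=O)OC | intermediate
16 | methyl 2-ethoxy-4-{(1S,3R)-3-[(5R)-2-methoxy-5-(methoxycarbonyl)-5-methyloxolan-2-yl]-1-[(triisopropylsilyl)oxy]butyl}furan-3-carboxylate (C1 ketal epimers) | CCOc1occ([C@@H](O[Si](C(C)C)(C(C)C)C(C)C)C[C@@H](C)C2(OC)CC[C@](C)(C(=O)OC)O2)c1C(=O)OC | intermediate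
17 | {2-ethoxy-4-[(1S,3R)-3-[(5R)-5-(hydroxymethyl)-2-methoxy-5-methyloxolan-2-yl]-1-[(triisopropylsilyl)oxy]butyl]furan-3-yl}methanol (C1 ketal epimers) | CCOc1occ([C@@H](O[Si](C(C)C)(C(C)C)C(C)C)C[C@@H](C)C2(OC)CC[C@](C)(CO)O2)c1CO | intermediate
18 | 3-(hydroxymethyl)-4-{(1S,3R)-3-[(2S,5R)-5-(hydroxymethyl)-2-methoxy-5-methyloxolan-2-yl]-1-[(triisopropylsilyl)oxy]butyl}furan-2(5H)-one | O=C1OCC([C@@H](O[Si](C(C)C)(C(C)C)C(C)C)C[C@@H](C)[C@]2(OC)CC[C@](C)(CO)O2)=C1CO | intermediate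
19 | 3-{[(tert-butyldimethylsilyl)oxy]methyl}-4-{(1S,3R)-3-[(2S,5R)-5-(hydroxymethyl)-2-methoxy-5-methyloxolan-2-yl]-1-[(triisopropylsilyl)oxy]butyl}furan-2(5H)-one | O=C1OCC([C@@H](O[Si](C(C)C)(C(C)C)C(C)C)C[C@@H](C)[C@]2(OC)CC[C@](C)(CO)O2)=C1CO[Si](C)(C)C(C)(C)C | intermediate
20 | (2R,5S)-5-{(2R,4S)-4-[4-{[(tert-butyldimethylsilyl)oxy]methyl}-5-oxo-2,5-dihydrofuran-3-yl]-4-[(triisopropylsilyl)oxy]butan-2-yl}-5-methoxy-2-methyloxolane-2-carbaldehyde | O=C1OCC([C@@H](O[Si](C(C)C)(C(C)C)C(C)C)C[C@@H](C)[C@]2(OC)CC[C@](C)(C=O)O2)=C1CO[Si](C)(C)C(C)(C)C | intermediate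
21 | lithium C5-alkoxide of (1S,4R,8S,10R)-13-[(tert-butyldimethylsilyl)oxy]-1,4-epoxy-5-hydroxy-1-methoxy-8-[(triisopropylsilyl)oxy]germacr-7(11)-en-12,6-olide (C5/C6 epimers) | CC(C)(C)[Si](C)(C)OCC1=C2C(C([O-])[C@@]3(C)CC[C@](OC)(O3)[C@H](C)C[C@@H]2O[Si](C(C)C)(C(C)C)C(C)C)OC1=O.[Li+] | intermediate
22 | C5-O-methanesulfonate of the aldol from 21 (C5/C6 epimers) | CC(C)(C)[Si](C)(C)OCC1=C2C(C(OS(C)(=O)=O)[C@@]3(C)CC[C@](OC)(O3)[C@H](C)C[C@@H]2O[Si](C(C)C)(C(C)C)C(C)C)OC1=O | intermediate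
23 | (1S,4R,5E,8S,10R)-13-[(tert-butyldimethylsilyl)oxy]-1,4-epoxy-1-methoxy-8-[(triisopropylsilyl)oxy]germacra-5,7(11)-dien-12,6-olide | CC(C)(C)[Si](C)(C)OCC1=C2/C(=C\[C@@]3(C)CC[C@](OC)(O3)[C@H](C)C[C@@H]2O[Si](C(C)C)(C(C)C)C(C)C)OC1=O | intermediate
24 | (1S,4R,5E,8S,10R)-1,4-epoxy-8,13-dihydroxy-1-methoxygermacra-5,7(11)-dien-12,6-olide | OCC1=C2/C(=C\[C@@]3(C)CC[C@](OC)(O3)[C@H](C)C[C@@H]2O)OC1=O | intermediate
25 | (1S,4R,5E,8S,10R)-1,4-epoxy-1,8,13-trihydroxygermacra-5,7(11)-dien-12,6-olide | OCC1=C2/C(=C\[C@@]3(C)CC[C@](O)(O3)[C@H](C)C[C@@H]2O)OC1=O | intermediate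
26 | (1S,4R,5E,8S,10R)-13-acetoxy-1,4-epoxy-1,8-dihydroxygermacra-5,7(11)-dien-12,6-olide | CC(=O)OCC1=C2/C(=C\[C@@]3(C)CC[C@](O)(O3)[C@H](C)C[C@@H]2O)OC1=O | intermediate
27 | (R)-3-chloro-2-hydroxy-2-methylpropanoic acid | OC(=O)[C@@](C)(O)CCl | starting material
28 | (2R)-3-chloro-2-hydroxy-2-methylpropanoic 2,4,6-trichlorobenzoic anhydride | O=C(OC(=O)[C@@](C)(O)CCl)c1c(Cl)cc(Cl)cc1Cl | intermediate
29 | (1S,4R,5E,8S,10R)-13-acetoxy-8-{[(2R)-3-chloro-2-hydroxy-2-methylpropanoyl]oxy}-1,4-epoxy-1-hydroxygermacra-5,7(11)-dien-12,6-olide (CNP0414417.3) | CC(=O)OCC1=C2/C(=C\[C@@]3(C)CC[C@](O)(O3)[C@H](C)C[C@@H]2OC(=O)[C@@](C)(O)CCl)OC1=O | target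

**Step count**
Total steps: 17. Longest linear sequence: 17 (1 → 29); 9, 14 and 27 are bought and enter at steps 7, 10 and 17.

**Three steps most likely to fail, each with one fallback**

Step 14 (ten-membered ring closure). A medium ring is closed by an aldol that competes with oligomerisation, and only one ketal epimer can bridge. The fallback closes the same C5=C6 bond by an intramolecular Wittig olefination instead; it sets out from 19 and comes back at 23. The butenolide of 19 is brominated at the γ-carbon through its dianion (LiN(SiMe3)2, 2.1 equiv, THF, −78 °C, then CBr4) to give γ-bromobutenolide F1. Triphenylphosphine (toluene, 60 °C) converts it into phosphonium bromide F2, and Dess–Martin oxidation of the C5 alcohol gives phosphonium aldehyde F3. Slow addition of F3 to Et3N in CH2Cl2 (1 mM) generates the stabilised ylide, which closes onto the aldehyde to give 23.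

Step 7 (conjugate addition of the lactate enolate). The thermally fragile enolate can add 1,2 or be quenched by proton transfer. The fallback makes the C1–C2 bond by sulfone acylation rather than the C3–C4 bond on the enone; it sets out from 7 (with enolate 10 made from 9 as in the route) and comes back at 11. Enolate 10 is added to phenyl vinyl sulfone (THF, −78 °C), still anti to the tert-butyl group, to give sulfonyl dioxolanone F4. F4 is deprotonated next to sulfur (LiN(i-Pr)2, THF, −78 °C) and acylated with Weinreb amide 7 (its alkyne C–H first masked with one equivalent of i-PrMgCl) to give β-keto sulfone F5. Reductive desulfonylation with SmI2 (THF/MeOH, −78 °C) gives 11.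

Step 17 (esterification with the unprotected tertiary α-hydroxy acid). The C8 alcohol is hindered and the free α-hydroxyl may interfere with activation. The fallback installs the chlorohydrin after the ester bond by epoxide opening; it sets out from 27 (and 26) and comes back at 29. Treatment of 27 with KOH (2 equiv, H2O, 0 °C, then careful acidification) closes the chlorohydrin to epoxy acid F6 without touching the stereocentre. Yamaguchi esterification of F6 with 26 gives epoxy ester F7. Anhydrous HCl (1 M in Et2O, −20 °C) opens the epoxide at its CH2 terminus and gives 29 with the (2R) side chain.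

**Further compounds**
F1 | step 14 | 5-bromo-3-{[(tert-butyldimethylsilyl)oxy]methyl}-4-{(1S,3R)-3-[(2S,5R)-5-(hydroxymethyl)-2-methoxy-5-methyloxolan-2-yl]-1-[(triisopropylsilyl)oxy]butyl}furan-2(5H)-one (C6 epimers) | O=C1OC(Br)C([C@@H](O[Si](C(C)C)(C(C)C)C(C)C)C[C@@H](C)[C@]2(OC)CC[C@](C)(CO)O2)=C1CO[Si](C)(C)C(C)(C)C
F2 | step 14 | triphenylphosphonium bromide from F1 (PPh3 in place of Br at C6) | O=C1OC([P+](c3ccccc3)(c3ccccc3)c3ccccc3)C([C@@H](O[Si](C(C)C)(C(C)C)C(C)C)C[C@@H](C)[C@]2(OC)CC[C@](C)(CO)O2)=C1CO[Si](C)(C)C(C)(C)C.[Br-]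
F3 | step 14 | C5 aldehyde of phosphonium bromide F2 | O=C1OC([P+](c3ccccc3)(c3ccccc3)c3ccccc3)C([C@@H](O[Si](C(C)C)(C(C)C)C(C)C)C[C@@H](C)[C@]2(OC)CC[C@](C)(C=O)O2)=C1CO[Si](C)(C)C(C)(C)C.[Br-]
F4 | step 7 | (2S,5R)-2-tert-butyl-5-methyl-5-[2-(phenylsulfonyl)ethyl]-1,3-dioxolan-4-one | O=S(=O)(CC[C@@]1(C)O[C@H](C(C)(C)C)OC1=O)c1ccccc1
F5 | step 7 | (2S,5R)-2-tert-butyl-5-methyl-5-[(4R,6S)-4-methyl-3-oxo-2-(phenylsulfonyl)-6-[(triisopropylsilyl)oxy]oct-7-yn-1-yl]-1,3-dioxolan-4-one (C2 epimers) | C#C[C@@H](O[Si](C(C)C)(C(C)C)C(C)C)C[C@@H](C)C(=O)C(C[C@@]1(C)O[C@H](C(C)(C)C)OC1=O)S(=O)(=O)c1ccccc1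
F6 | step 17 | (S)-2-methyloxirane-2-carboxylic acid | OC(=O)[C@]1(C)CO1
F7 | step 17 | (1S,4R,5E,8S,10R)-13-acetoxy-1,4-epoxy-1-hydroxy-8-{[(2S)-2-methyloxirane-2-carbonyl]oxy}germacra-5,7(11)-dien-12,6-olide | CC(=O)OCC1=C2/C(=C\[C@@]3(C)CC[C@](O)(O3)[C@H](C)C[C@@H]2OC(=O)[C@]4(C)CO4)OC1=O
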